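## Retrosynthetic overview

1. Feature: on the benzene ring, C7a (bearing N1) and C3a (bearing C3) are neighbours. C3a sits beside C4–Br and C7a beside C7–H, so an aryne across C3a≡C7a (3,5-dibromobenzyne) should take the nucleophile N1 at C7a and carry the carbanion at C3a.
2. Key disconnection: N1–C7a and C3–C3a are cut together, giving 3,5-dibromobenzyne (masked as an ortho-silylaryl triflate) and methyl N-Boc-dehydroalaninate. The five-membered ring is the only ring formed; the benzene ring is bought.
3. The aryne precursor goes back to 2,4,6-tribromophenol by O-silylation, ortho Br/Li exchange with retro-Brook shift, and triflation.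
4. The C2 ester of the indoline is a traceless activator. Saponification and oxidative decarboxylation aromatise to N-Boc-4,6-dibromoindole, and Boc is then removed.
5. C2–Br is cut last, back to the lactam C=O of 4,6-dibromooxindole (POBr3), which comes from C2–H borylation/oxidation of 4,6-dibromoindole.

Key step: step 3

Remark on the chemistry: C5–H lies between two bromines and is assumed to compete with C2–H for a lithium amide (halogen dance, bromide loss), so the main line installs C2–Br without strong base and keeps a C2 metalation only as a reserve.

## Route

Step 1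
Reactants: 1 2,4,6-tribromophenol
Product: 2 (2,4,6-tribromophenoxy)trimethylsilane
Conditions: (Me3Si)2NH (0.7 equiv), THF, 70 °C; volatiles removed in vacuo, used crude under argon
Reagents that add atoms: hexamethyldisilazane, C[Si](C)(C)N[Si](C)(C)C
Why: O-silylation of an acidic phenol with a silazane needs no added base and releases only ammonia, so the moisture-sensitive aryl silyl ether can be carried on without purification.

Step 2
Reactants: 2 (2,4,6-tribromophenoxy)trimethylsilane
Product: 5 2,4-dibromo-6-(trimethylsilyl)phenyl trifluoromethanesulfonate, via ortho-lithiated silyl ether 3 (not isolated), via lithium silylphenoxide 4 (not isolated)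
Conditions: n-BuLi (1.05 equiv), THF, −100 to −80 °C; then Tf2O (1.2 equiv), −100 to −80 °C; cold aq NaHCO3
Reagents that add atoms: trifluoromethanesulfonic anhydride, O=S(=O)(OS(=O)(=O)C(F)(F)F)C(F)(F)F
Why: Bromine–lithium exchange, retro-Brook O-to-C silyl shift and O-triflation form the standard one-pot entry to ortho-silylaryl triflates; the two ortho bromines are equivalent, exchange beside oxygen is favoured over the para bromine, and the irreversible silyl shift drains any equilibrating aryllithium through the ortho isomer.

Step 3
Reactants: 5 2,4-dibromo-6-(trimethylsilyl)phenyl trifluoromethanesulfonate; 6 methyl 2-[(tert-butoxycarbonyl)amino]acrylate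
Product: 10 methyl 1-(tert-butoxycarbonyl)-4,6-dibromoindoline-2-carboxylate (racemic), via 3,5-dibromobenzyne 7 (not isolated), via ortho-bromoaryl anion 8 (not isolated), via cyclised ester enolate 9 (not isolated)
Conditions: 6 (1.0 equiv), Bu4N[Ph3SiF2] (TBAT, 2.0 equiv), THF, 0 → 23 °C; 5 (1.5 equiv) in THF added slowly by syringe pump
Reagents that add atoms: none
Why: Fluoride from the silicate attacks the silicon of 5 and triflate leaves to give aryne 7; the carbamate nitrogen of 6 (deprotonated by fluoride or by 9 from the preceding turnover) adds to the aryne carbon that has no brominated neighbour (N1–C7a), anion 8 adds to the acrylate CH2 (C3–C3a), and enolate 9 takes the N–H proton of the next molecule of 6. The reaction type is the known fluoride-triggered formal (3+2) annulation of arynes with N-carbamoyl dehydroamino esters to indoline-2-carboxylates, applied here to a 3-haloaryne. The five-membered ring closes by a 5-endo-trig conjugate addition, which is feasible because the carbanion lone pair lies in the arene plane and the N-aryl enamide can twist its alkene into reach. C2 is set by unselective protonation of the planar enolate, so 10 is racemic, which does not matter because C2 becomes sp2 in step 5. The step needs regioselective capture of the unsymmetrical aryne: the C–Br bond beside the triple bond distorts it so that the remote carbon is the more electrophilic one and charge builds up next to bromine, the bulky Boc-bearing nitrogen also avoids the bromine side, and the second bromine (future C6), para to the carbanion, has only a weak opposing influence. Ring closure must also outrun bromide loss or protonation of 8, which the tethered acceptor, the aprotic medium and the low stationary aryne concentration should secure.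

Step 4
Reactants: 10 methyl 1-(tert-butoxycarbonyl)-4,6-dibromoindoline-2-carboxylate (racemic)
Product: 11 1-(tert-butoxycarbonyl)-4,6-dibromoindoline-2-carboxylic acid (racemic)
Conditions: LiOH·H2O (2 equiv), THF/MeOH/H2O, 0 °C → rt; then 1 M HCl to pH 3, 0 °C
Reagents that add atoms: lithium hydroxide, [Li+].[OH-]
Why: Saponification of an unhindered methyl ester, to which the indoline carbamate and the aryl bromides are inert, as they are to the brief cold acidification.

Step 5
Reactants: 11 1-(tert-butoxycarbonyl)-4,6-dibromoindoline-2-carboxylic acid (racemic)
Product: 12 tert-butyl 4,6-dibromo-1H-indole-1-carboxylate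
Conditions: Pb(OAc)4 (1.3 equiv), Cu(OAc)2·H2O (10 mol %), pyridine (1.5 equiv), PhCl, 80 °C
Reagents that add atoms: none
Why: Kochi-type oxidative decarboxylation of an N-acyl alpha-amino acid, in which tetravalent lead (helped by divalent copper) removes CO2 and two electrons from the nitrogen-stabilised C2 and loss of a C3 proton is driven by aromatisation, so the alkene-forming outcome is the deactivated N-Boc indole.

Step 6
Reactants: 12 tert-butyl 4,6-dibromo-1H-indole-1-carboxylate
Product: 13 4,6-dibromo-1H-indole
Conditions: NaOMe (0.2 equiv), MeOH/THF, rt
Reagents that add atoms: none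
Why: Methanolysis (transacylation) of an indole N-carbamate, in which the electron-poor dibromoindolide is a good leaving group, so catalytic methoxide should remove Boc at room temperature without touching the aryl bromides.

Step 7
Reactants: 13 4,6-dibromo-1H-indole
Product: 15 4,6-dibromo-1,3-dihydro-2H-indol-2-one (4,6-dibromooxindole), via 2-borylated indole 14 (not isolated)
Conditions: B2pin2 (1.0 equiv), [Ir(OMe)(cod)]2 (1.5 mol %), 4,4′-di-tert-butyl-2,2′-bipyridine (3 mol %), THF, 50 °C; evaporate; then KHSO5 (as 2KHSO5·KHSO4·K2SO4, 1.2 equiv), acetone/H2O, 0 °C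
Reagents that add atoms: bis(pinacolato)diboron, CC1(C)OB(OC1(C)C)B1OC(C)(C)C(C)(C)O1 (boron group of 14 only); potassium peroxymonosulfate, [K+].[O-]S(=O)(=O)OO (oxygen of 15)
Why: Iridium-catalysed C–H borylation of an N–H indole goes to C2 and tolerates C–Br bonds, here with C3 (peri to C4–Br), C5 (between two bromines) and C7 (beside C6–Br) sterically closed, and the known one-pot peroxide oxidation of the C–B bond gives the C2–O compound, which rests as its lactam tautomer.

Step 8
Reactants: 15 4,6-dibromo-1,3-dihydro-2H-indol-2-one
Product: 16 2,4,6-tribromo-1H-indole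
Conditions: POBr3 (2.0 equiv), imidazole (1.2 equiv), 1,2-dichloroethane, 80 °C; cold aq NaHCO3; chromatography on Et3N-deactivated silica, product kept cold and dark
Reagents that add atoms: phosphoryl bromide, O=P(Br)(Br)Br
Why: Deoxygenative bromination of a lactam (imidoyl bromide formation), the standard conversion of oxindoles into 2-bromoindoles, in which phosphorus activates the lactam oxygen, bromide replaces it at C2 and tautomerisation restores the indole, with no electrophilic bromine present to attack C3, C5 or C7.

## Compound list

1 | 2,4,6-tribromophenol | Oc1c(Br)cc(Br)cc1Br | starting material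
2 | (2,4,6-tribromophenoxy)trimethylsilane | C[Si](C)(C)Oc1c(Br)cc(Br)cc1Br | intermediate
3 | [3,5-dibromo-2-(trimethylsilyloxy)phenyl]lithium | [Li]c1cc(Br)cc(Br)c1O[Si](C)(C)C | intermediate
4 | lithium 2,4-dibromo-6-(trimethylsilyl)phenoxide | [Li+].[O-]c1c(Br)cc(Br)cc1[Si](C)(C)C | intermediate
5 | 2,4-dibromo-6-(trimethylsilyl)phenyl trifluoromethanesulfonate | C[Si](C)(C)c1cc(Br)cc(Br)c1OS(=O)(=O)C(F)(F)F | intermediate
6 | methyl 2-[(tert-butoxycarbonyl)amino]acrylate | C=C(NC(=O)OC(C)(C)C)C(=O)OC | starting material
7 | 3,5-dibromobenzyne (3,5-dibromo-1,2-didehydrobenzene) | BrC1=CC(Br)=CC#C1 | intermediate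
8 | 2,4-dibromo-6-{(tert-butoxycarbonyl)[1-(methoxycarbonyl)ethenyl]amino}phenyl anion (Bu4N+ counter-ion omitted) | C=C(C(=O)OC)N(C(=O)OC(C)(C)C)c1cc(Br)cc(Br)[c-]1 | intermediate
9 | ester enolate of 10 (C2 sp2, Bu4N+ counter-ion omitted) | COC([O-])=C1Cc2c(Br)cc(Br)cc2N1C(=O)OC(C)(C)C | intermediate
10 | methyl 1-(tert-butoxycarbonyl)-4,6-dibromoindoline-2-carboxylate (racemic) | COC(=O)C1Cc2c(Br)cc(Br)cc2N1C(=O)OC(C)(C)C | intermediate
11 | 1-(tert-butoxycarbonyl)-4,6-dibromoindoline-2-carboxylic acid (racemic) | OC(=O)C1Cc2c(Br)cc(Br)cc2N1C(=O)OC(C)(C)C | intermediate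
12 | tert-butyl 4,6-dibromo-1H-indole-1-carboxylate | CC(C)(C)OC(=O)n1ccc2c(Br)cc(Br)cc21 | intermediate
13 | 4,6-dibromo-1H-indole | Brc1cc(Br)c2cc[nH]c2c1 | intermediate
14 | 4,6-dibromo-2-(4,4,5,5-tetramethyl-1,3,2-dioxaborolan-2-yl)-1H-indole | CC1(C)OB(OC1(C)C)c1cc2c(Br)cc(Br)cc2[nH]1 | intermediate
15 | 4,6-dibromo-1,3-dihydro-2H-indol-2-one | O=C1Cc2c(Br)cc(Br)cc2N1 | intermediate
16 | 2,4,6-tribromo-1H-indole | Brc1cc(Br)c2cc(Br)[nH]c2c1 | target

## Step count and risks

Total step count: 8. Longest linear sequence: 8 steps (1 → 16); 6 enters as a purchased partner in step 3.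

**Step 3 (aryne annulation).**
- What may go wrong: proton transfer to the aryl anion before it reaches the acrylate, which leaves N-arylation without ring closure.
- The neighbouring bromide may be expelled, with onward aryne chemistry.
- The anion may attack the ester carbonyl instead of the alkene.
- The regioselectivity of nitrogen attack may erode.
- Fallback: the two bonds are made in separate operations, setting out from 5. The aryne is released with CsF in MeCN at rt in the presence of commercial N-(2,2-dimethoxyethyl)-4-methylbenzenesulfonamide. This is a plain aryne N-arylation in which protonation of the aryl anion is the wanted outcome, and it should give N-(3,5-dibromophenyl)-N-(2,2-dimethoxyethyl)-4-methylbenzenesulfonamide F1. TiCl4 in toluene at 110 °C then closes C3–C3a by intramolecular Friedel–Crafts attack of the activated acetal on one of the two equivalent ortho positions, with loss of two methanol, to give 4,6-dibromo-1-(4-methylbenzenesulfonyl)-1H-indole F2. KOH in MeOH/THF removes the sulfonyl group, and the sequence comes back to the route at 13, in place of steps 3 to 6.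

**Step 8 (lactam to 2-bromoindole).**
- What may go wrong: acid-promoted self-condensation of the lactam with the product.
- Activation of the electron-poor lactam may be sluggish.
- The 2-bromoindole may hydrolyse or decompose during work-up and chromatography.
- Fallback: bromine is delivered to a C2 carbanion instead of to a lactam, setting out from 12. TMPMgCl·LiCl (THF, −20 to 0 °C) is guided by the Boc carbonyl to C2–H and should give tert-butyl 4,6-dibromo-2-(chloromagnesio)-1H-indole-1-carboxylate F3. Quenching with BrCCl2CCl2Br gives tert-butyl 2,4,6-tribromo-1H-indole-1-carboxylate F4. NaOMe (0.2 equiv) in MeOH/THF at rt removes Boc, and the sequence comes back at 16, in place of steps 6 to 8.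
- The magnesium amide is preferred to a lithium amide because metalation that strays to C5–H would give an arylmagnesium that should neither expel bromide nor start a halogen dance at this temperature. The open question of C2 versus C5 selectivity is why this shorter path is the reserve.

**Step 5 (oxidative decarboxylation).**
- What may go wrong: capture of the oxidised C2 by acetate without elimination.
- The new indole may be acetoxylated further.
- Boc may be partly lost at the Lewis-acidic lead salts.
- Fallback: dehydrogenation first and redox-neutral decarboxylation afterwards, setting out from 10. TFA in CH2Cl2 gives methyl 4,6-dibromoindoline-2-carboxylate F5 (racemic). DDQ in toluene at rt dehydrogenates the N–H indoline to methyl 4,6-dibromo-1H-indole-2-carboxylate F6. NaOH in aqueous MeOH gives 4,6-dibromo-1H-indole-2-carboxylic acid F7. Silver-catalysed protodecarboxylation (Ag2CO3 10 mol %, AcOH 5 mol %, DMSO, 120 °C) brings the sequence back to the route at 13, in place of steps 4 to 6.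

## Further compounds

F1 | step 3 | N-(3,5-dibromophenyl)-N-(2,2-dimethoxyethyl)-4-methylbenzenesulfonamide | COC(CN(c1cc(Br)cc(Br)c1)S(=O)(=O)c1ccc(C)cc1)OC
F2 | step 3 | 4,6-dibromo-1-(4-methylbenzenesulfonyl)-1H-indole | Cc1ccc(cc1)S(=O)(=O)n1ccc2c(Br)cc(Br)cc21
F3 | step 8 | tert-butyl 4,6-dibromo-2-(chloromagnesio)-1H-indole-1-carboxylate | CC(C)(C)OC(=O)n1c([Mg]Cl)cc2c(Br)cc(Br)cc21
F4 | step 8 | tert-butyl 2,4,6-tribromo-1H-indole-1-carboxylate | CC(C)(C)OC(=O)n1c(Br)cc2c(Br)cc(Br)cc21
F5 | step 5 | methyl 4,6-dibromoindoline-2-carboxylate (racemic) | COC(=O)C1Cc2c(Br)cc(Br)cc2N1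
F6 | step 5 | methyl 4,6-dibromo-1H-indole-2-carboxylate | COC(=O)c1cc2c(Br)cc(Br)cc2[nH]1
F7 | step 5 | 4,6-dibromo-1H-indole-2-carboxylic acid | OC(=O)c1cc2c(Br)cc(Br)cc2[nH]1
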